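(The constants are assumed; no experiment stands behind them.)

The reagent is the purse of this flask, so we count it first.

left-handed substrate 0.20 M; reagent 1.50 equiv; free catalyst 10 mol%; right-handed substrate 0.20 M; time 5.0 d

    free catalyst + right-handed substrate ⇌ catalyst intermediate B (K1 = 11 M⁻¹, k1 = 6.83 M⁻¹ min⁻¹)
    free catalyst + left-handed substrate ⇌ catalyst intermediate A (K2 = 13.1 M⁻¹, k2 = 27.7 M⁻¹ min⁻¹)
    free catalyst → spent catalyst (k3 = 7.48 × 10⁻⁴ min⁻¹)
    left-handed product ⇌ right-handed product (k4 = 0.00799 min⁻¹)
    reagent + catalyst intermediate B → free catalyst + right-handed product (k5 = 0.630 M⁻¹ min⁻¹)
    reagent + catalyst intermediate A → free catalyst + left-handed product (k6 = 1.37 M⁻¹ min⁻¹)

* why nothing more happens at 5.0 d, or that something still does (all of the left-handed substrate has reacted / the reagent has run out first / it is still moving / forward and back rates have come level / no working catalyst is left)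
* how much left-handed product there is at 5.0 d, in percent of the left-handed substrate and right-handed substrate together charged
* how much right-handed product there is at 5.0 d, in percent of the left-handed substrate and right-handed substrate together charged
* how much right-handed substrate there is at 5.0 d, in percent of the left-handed substrate and right-handed substrate together charged

- free catalyst is single-handed; left-handed substrate and right-handed substrate are mirror images of each other, charged as a racemate, each of them at the stated concentration
- the reaction counts as stopped when no species that holds the left-handed substrate and right-handed substrate together changes by six tenths of a point or more over the second half of the time
- run time (flask): 5.0 d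

Every product molecule costs one reagent, whichever hand it has. So we carry the reagent budget, the share of both substrates together that the charged reagent can turn into product: 1.50 equiv counted on the left-handed substrate, spread over both, gives 75.0%. That is short of the whole racemate, which makes the reagent our candidate for limiting reagent.

Two extreme flasks can be solved in the head, both spending the whole budget. With a free catalyst blind to handedness, each substrate would keep 12.5% of the two together. With a free catalyst that finished the left-handed substrate first, the right-handed substrate would keep 25.0%. Our flask lies between these. With binding near equilibrium, the selectivity factor favours the left-handed substrate by 2.59, so we place [right-handed substrate] between those two figures.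

Will the budget be spent? At the start, with both intermediates at their binding equilibria, we reckon a reagent half-life of 0.0282 d. Free catalyst, by its decay step alone, has a half-life of 0.644 d, so at that starting rate we expect the reagent to go first. The two products relax towards each other with a half-life of 0.723 h, short against 5.0 d, so we commit to 37.5% of each.

The forecast differs from us. It says all of the left-handed substrate has reacted, with 50% left-handed product, 50% right-handed product and 0% right-handed substrate, holding that “both substrate enantiomers are used up within hours”. Those are the numbers one gets with [reagent] held at its starting value.

The simulation says the reagent has run out first, with 37.5% left-handed product, 37.5% right-handed product and 20.3% right-handed substrate. At 5.00 d this flask keeps 0% of its reagent against 41% of its right-handed substrate, and its two products add to 75.0%, against a budget of 75.0%. The neighbour flask charged with 0.380 equiv of reagent has a budget of 19.0%; at 5.00 d its reagent stands at 0%, and its left-handed product and right-handed product, 9.50% and 9.50%, add to 19.0%.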